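(The data were computed from invented constants, and the scatter is random.)

The product read at the end is a mix of E and G, which are mirror images, so their balance holds equal amounts and no excess. What the end excess measures is how much of the excess made from L has not yet gone that way.

| flask | L | J | D | remark | time |
|---|---|---|---|---|---|
| north-east | 0.50 M | 0.50 M | 2 M (in portions, 2) | run made earlier; portions every 3.0 h |  |
| west | 1 M | 1 M | 1 M (in portions, 2) | run made earlier; portions every 3.0 h |  |
| theta | 1.0 M | 1.0 M | 2.00 M (in portions, 2) | the portions of D follow each other after 3.0 h, the first at the start | 10 h |
| eta | 1.0 M | 1.0 M | 2.00 M (in portions, 2) | the portions of D follow each other after 5.0 h, the first at the start | 10 h |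
| delta | 1.0 M | 1.0 M | 2.00 M (in portions, 2) | the portions of D follow each other after 6.0 h, the first at the start | 10 h |
| beta | 1.0 M | 1.0 M | 2.00 M (in portions, 2) | the portions of D follow each other after 10 h, the first at the start | 10 h |

| run | time / h | E / % | G / % | L / % |
|---|---|---|---|---|
| north-east | 0.500 | 0.3 | 0.5 | 49.9 |
| north-east | 0.833 | 0.7 | 0 | 49.2 |
| north-east | 1.33 | 1.3 | 0.1 | 49.1 |
| north-east | 2.00 | 2.1 | 0 | 47.9 |
| north-east | 4.00 | 4.4 | 1.4 | 44.9 |
| north-east | 6.00 | 7.3 | 2.3 | 41.5 |
| west | 0.500 | 0.1 | 0 | 50.1 |
| west | 1.50 | 0.5 | 0.2 | 49.3 |
| west | 3.00 | 1.2 | 0.5 | 48.5 |
| west | 4.00 | 2.5 | 0.7 | 47.4 |
| west | 6.00 | 3.7 | 1.4 | 45.5 |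

(standard deviation of a reading: 0.3 percentage points)

- D is single-handed; L and J are mirror images of each other, charged as a racemate, each of them at the stated concentration
- the numbers in the tables scatter by 0.3 percentage points (one standard deviation)
- an excess is the difference of the two amounts in percent of their sum
- "hardly changes" means that all values lie within two and a half points (for a concentration: within two and a half percent of the largest)
- the handed part of D does not stay in what it makes, so the products of the two hands are mirror images too

- excess of E over G at the end for theta, eta, delta, beta, in this order
- how the row runs (hardly changes / falls all the way / rises, then falls / falls, then rises / rises all the way)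

The first rung is the flipping of E into G. At the last readings of the north-east and west runs, L has lost more than E holds, by 1.20% and 0.800% of the charge. Held against the area under E minus G, taken as a triangle, these gaps read as a constant of 0.0913 /h each way. The excess therefore decays at twice that rate, and the memory half-life, the time in which an excess left alone loses half of itself, reads 3.79 h.

The next rung is L, whose pseudo-first-order half-life under the whole charge of D reads 16.7 h, far slower than the memory. Making may thus be taken as following D. The last rung is J, which the north-east run reads as slower than L by a selectivity factor of 7.73, so fresh product is reckoned to carry an excess of 77.1%.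

Each hour of making then counts by the D standing in it and by the decay over the hours left. In flask beta the last portion comes at the reading, so making is taken as even, and a decay rate of 0.183 /h averaged over the run gives a surviving share of 0.459, a reckoned end excess of 35.4%. In flask delta making is taken to double after 6.0 h, the share is 0.531, and the reckoned end excess is 40.9%.

The forecast gives 40.7%, 42.4%, 43.1% and 39%, so the row rises, then falls, on the ground that “Early dosing makes more product but gives it longer to racemise”; it stands above this reckoning.

The flasks end at 34.1%, 36.4%, 37.1% and 31.7%: the row rises, then falls.

    D → X (k = 1.50 × 10⁻⁴ /h)
    E ⇌ G (k = 0.100 /h)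
    D + L → E (k = 0.0220 /M/h)
    D + J → G (k = 0.00240 /M/h)

Among the steps, the flipping of E and G has the largest single effect on the change from flask delta to flask beta, which is −5.4 percentage points with it and 0.69 points without it. With that flipping taken away, flask beta ends at 78.8% instead of 31.7%, a surviving share of 0.402 against the 0.459 reckoned from the memory half-life of 3.79 h. On flask theta, where making doubles after 3.0 h, that half-life gives a share of 0.503. Flask theta itself, at 34.1% with the flipping and 77.6% without it, keeps 0.439.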